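The incoming ligand replaces the leaving ligand on the starting complex and gives the complex with one exchanged. I wanted to know which way of charging leaves most of that complex at the end.

| flask | starting complex | incoming ligand | leaving ligand | remark | time |
|---|---|---|---|---|---|
| summer | 0.050 M | 0.040 M | 0.025 M | run made earlier |  |
| dusk | 0.050 M | 0.040 M | 0.035 M | run made earlier |  |
| dawn | 0.050 M | 0.040 M | 0.055 M | run made earlier |  |
| autumn | 0.050 M | 0.060 M | 0.025 M | run made earlier |  |
| teal | 0.050 M | 0.0400 M | 0.0250 M | everything together at the start | 20 min |
| green | 0.050 M (fed, over 15 min) | 0.0400 M | 0.0250 M | all else is in the flask from the start; the feed brings no volume worth counting | 20 min |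
| red | 0.050 M | 0.0400 M (fed, over 15 min) | 0.0250 M | all else is in the flask from the start; the feed brings no volume worth counting | 20 min |

| run | time / min | complex with one exchanged / % | starting complex / % |
|---|---|---|---|
| summer | 2.00 | 6.2 | 93.6 |
| summer | 4.00 | 10.9 | 87.4 |
| summer | 6.00 | 13.5 | 83.0 |
| summer | 8.00 | 15.6 | 80.7 |
| summer | 10.0 | 16.7 | 78.2 |
| summer | 12.0 | 18.4 | 77.2 |
| dusk | 1.33 | 4.6 | 94.9 |
| dusk | 2.00 | 6.1 | 92.2 |
| dusk | 4.00 | 10.6 | 86.2 |
| dusk | 6.00 | 13.3 | 83.8 |
| dusk | 10.0 | 17.4 | 77.9 |
| dusk | 15.0 | 20.3 | 75.0 |
| dawn | 1.00 | 3.7 | 95.1 |
| dawn | 3.00 | 8.7 | 91.0 |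
| dawn | 6.00 | 14.3 | 82.7 |
| dawn | 8.00 | 15.5 | 79.8 |
| dawn | 12.0 | 18.0 | 77.2 |
| dawn | 15.0 | 19.5 | 74.7 |
| autumn | 1.33 | 6.6 | 92.0 |
| autumn | 4.00 | 16.2 | 82.3 |
| autumn | 8.00 | 22.5 | 71.4 |
| autumn | 12.0 | 26.0 | 67.2 |
| autumn | 15.0 | 26.2 | 64.7 |

(standard deviation of a reading: 0.5 percentage points)

- for leaving ligand the crystals are counted in
- as a solid, counted per litre of solution: crystals
- the earlier runs were read with a standard deviation of 0.5 percentage points
- reactions considered so far: starting complex + incoming ligand -> leaving ligand + complex with one exchanged; complex with one exchanged + incoming ligand -> leaving ligand + complex with two exchanged; complex with two exchanged + incoming ligand -> leaving ligand + complex with three exchanged; complex with one exchanged <-> isomer of the product; crystals <-> leaving ligand; incoming ligand -> decomposed reagent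

- which flask leads in amount of complex with one exchanged, in percent of the starting complex charged ("all alike" within 1.5 percentage points) (teal / green / red / all alike)
- how much complex with one exchanged is there at the end, in percent of the starting complex charged: teal
- how much complex with one exchanged is there at the end, in percent of the starting complex charged: green
- how much complex with one exchanged is there at the end, in percent of the starting complex charged: red

At 6.00 min the starting complex read 83.0% in summer, 83.8% in dusk and 82.7% in dawn, although dawn held more leaving ligand, so I set that ligand aside. Autumn, with 1.50 times the incoming ligand, showed 1.45 times summer's logarithmic loss of starting complex by 4.00 min, so the fractional rate of that loss follows the ligand. In summer this rate read 0.0337 min⁻¹ over the first 4.00 min but 0.0111 min⁻¹ between 8.00 min and 12.0 min, far lower, and from these scattered readings that drift reads as a ligand lifetime of 7.20 min and a starting rate of 0.0444 min⁻¹.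

The bench habit is to treat the reaction as pseudo-first-order and multiply starting rate by time, which gives 0.889 for teal. That needs a time short against the lifetime, yet teal runs 2.78 lifetimes. I therefore used starting rate times lifetime, 0.320, the reach: the logarithmic loss of starting complex expected from a whole ligand charge of summer's size. The loss so far is the reach times the share of ligand gone. Summer's last reading puts 80.7% of the converted complex in the one-exchanged form.

That gave me 20.9% for teal and 18.0% for red. Green's complex meets decaying ligand, so I reckoned 8.74% for that flask.

The forecast also chose teal, with 22%, 14.5% and 19.5% for teal, green and red, its green above mine, saying “the late-fed complex meets ligand already decayed”. The flasks gave teal the lead, with 20.9% in teal, 12.5% in green, above my 8.74%, and 18.2% in red.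

    starting complex + incoming ligand → leaving ligand + complex with one exchanged (k = 0.0180 M⁻¹ s⁻¹)
    complex with one exchanged + incoming ligand → leaving ligand + complex with two exchanged (k = 0.0140 M⁻¹ s⁻¹)
    complex with two exchanged + incoming ligand → leaving ligand + complex with three exchanged (k = 0.0130 M⁻¹ s⁻¹)
    complex with one exchanged ⇌ isomer of the product (K = 0.170, k = 0.00130 s⁻¹)
    crystals ⇌ leaving ligand, rate k5*(cs5 - [leaving ligand]) while solid is left; crystals form when [leaving ligand] > cs5 (solubility = 0.680 mM, k = 0.0720 s⁻¹)
    incoming ligand → decomposed reagent (k = 0.00120 s⁻¹)

Teal had not come to rest at 20.0 min: 8.61% of its ligand remained, and reach times that share promised a further 2 percentage points of starting complex. At 200 min, with the ligand at 0%, the starting complex stood at 70.5% against 72.7%, and the complex with one exchanged at 22.3%. Green kept 12.4% of its ligand, which promised 3.3 points. Left ten times as long, until 200 min, green's starting complex went from 84.3% to 80.7%, and its complex with one exchanged rose from 12.5% to 15.0%.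

All runs are simulated from invented constants.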